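**Retrosynthetic overview**

1. Numbering (germacrane type): ring carbons C1–C10, ether O between C1 and C5, oxirane on C4 (CH2 = C15), lactone O on C6, C7 carries C11(=C13)–C12, methacrylate on C8, C9=C10, C14 = CHO. Late stage: the oxirane is made last from the 4(15)-alkene, C14 is unveiled from a silyl ether, and the lactone closes after reduction of a C6 ketone.
2. Key disconnection: the C7–C8 bond with shift of the double bond (retro-Claisen). The enabling feature is the γ,δ-unsaturated ketone unit O=C6–C7–C8–C9=C10 inside the eight-membered oxocene (O, C1, C10, C9, C8, C7, C6, C5), with the ether O between C1 and C5 as a three-atom tether. The oxocene therefore comes from the six-membered 1,4-dioxane (O, C5, C6, O', C10, C1) of a 3,9-dioxabicyclo[3.3.1]nonane by a two-atom ring expansion that also closes the ten-membered carbocycle.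
3. Dioxane ring: the tertiary C10–OH adds to a C5 alkyne with Pd-coupling to methyl 2-bromoacrylate (brings C11–C13, E enol ether). The C8 oxygen and the methacrylate arrive together as a Z enol ester made from a C10 alkyne.
4. Oxane ring: α-methylene δ-lactone + acetylide, then silane reduction (2,6-cis). The chain comes from an epoxide and the dianion of methallyl alcohol; C1 comes from D-erythrulose and C10 from a chelation-controlled alkynylation.
5. Ring order: oxane → 1,4-dioxane → oxocene and cyclodecene (key step) → γ-lactone → oxirane.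

Key step: step 13

Remark (assumption): D-erythrulose is taken as the purchased single enantiomer; atom labels C1–C15 in the text are those of overview line 1.

**Route**

Step 1
Reactants: 1 D-erythrulose; 2 2,2-dimethoxypropane
Product: 3 1-[(4R)-2,2-dimethyl-1,3-dioxolan-4-yl]-2-hydroxyethan-1-one
Conditions: 2,2-dimethoxypropane, acetone, CSA (cat.), rt
Reagents that add atoms: 2,2-dimethoxypropane, COC(C)(C)OC
Why: Acid-catalysed transacetalisation should close the dioxolane on the vicinal 3,4-diol and leave the primary α-hydroxy ketone free, with the stereocentre (later C1) untouched.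

Step 2
Reactants: 3; 4 tert-butyl(chloro)diphenylsilane
Product: 5 2-[(tert-butyldiphenylsilyl)oxy]-1-[(4R)-2,2-dimethyl-1,3-dioxolan-4-yl]ethan-1-one
Conditions: TBDPSCl, imidazole, CH2Cl2, 0 °C to rt
Reagents that add atoms: tert-butyl(chloro)diphenylsilane, CC(C)(C)[Si](Cl)(c1ccccc1)c1ccccc1
Why: Silyl ether formation at the only free hydroxyl; the bulky, poorly coordinating silyl ether leaves the dioxolane oxygen as the only chelating site for step 3.

Step 3
Reactants: 5; 6 ethynyl(trimethyl)silane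
Product: 7 (2S)-1-[(tert-butyldiphenylsilyl)oxy]-2-[(4R)-2,2-dimethyl-1,3-dioxolan-4-yl]-4-(trimethylsilyl)but-3-yn-2-ol
Conditions: 6, EtMgBr, THF, 0 °C to rt; then 5, Et2O, −78 to −30 °C; aq. NH4Cl
Reagents that add atoms: ethynyl(trimethyl)silane, C[Si](C)(C)C#C
Why: Cram-chelate-controlled Grignard addition: Mg bridges the ketone oxygen and the α-oxygen of the dioxolane, and the alkynyl group should enter from the side of the α-hydrogen (anti to the dioxolane CH2), which sets the tertiary carbinol C10.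

Step 4
Reactants: 7
Product: 8 (2R,3S)-3-{[(tert-butyldiphenylsilyl)oxy]methyl}-5-(trimethylsilyl)pent-4-yne-1,2,3-triol
Conditions: AcOH/H2O 4:1, 40 °C
Reagents that add atoms: none
Why: Acid hydrolysis of the acetonide (acetal cleavage), which the silyl ether, the C-silyl alkyne and the tertiary propargylic alcohol should tolerate.

Step 5
Reactants: 8
Product: 10 (2S)-1-[(tert-butyldiphenylsilyl)oxy]-2-[(2R)-oxiran-2-yl]-4-(trimethylsilyl)but-3-yn-2-ol, via primary tosylate 9 (not isolated)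
Conditions: TsCl, Bu2SnO (2 mol%), Et3N, CH2Cl2, 0 °C; then NaH, THF, 0 °C
Reagents that add atoms: none
Why: Tin-catalysed sulfonylation is selective for the primary hydroxyl of the 1,2-diol, and intramolecular Williamson closure (3-exo-tet) by the secondary alkoxide gives the terminal epoxide with retention at C1; methanolic base is avoided to keep the C-silyl group.

Step 6
Reactants: 10; 11 2-methylprop-2-en-1-ol
Product: 12 (3S,4R)-3-{[(tert-butyldiphenylsilyl)oxy]methyl}-7-methylidene-1-(trimethylsilyl)oct-1-yne-3,4,8-triol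
Conditions: 11, n-BuLi (2 equiv), TMEDA, Et2O/hexane, 0 °C to rt; then 10 (0.3 equiv), THF, −78 to 0 °C; aq. NH4Cl
Reagents that add atoms: 2-methylprop-2-en-1-ol, C=C(C)CO
Why: The C,O-dilithio dianion of methallyl alcohol (a symmetrical allyl anion) should open the epoxide at its terminal carbon (SN2), joining C2 to C3 and bringing C4(=C15) and C5, while the tertiary lithium alkoxide stays a spectator at low temperature.

Step 7
Reactants: 12
Product: 13 (6R)-6-[(2S)-1-[(tert-butyldiphenylsilyl)oxy]-2-hydroxy-4-(trimethylsilyl)but-3-yn-2-yl]-3-methylideneoxan-2-one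
Conditions: TEMPO (20 mol%), PhI(OAc)2 (2.5 equiv), CH2Cl2, rt
Reagents that add atoms: none
Why: TEMPO/PhI(OAc)2 oxidative lactonisation of a 1,5-diol: the primary allylic alcohol is oxidised first, the aldehyde is trapped by the C1 hydroxyl as the six-membered lactol, and this is oxidised to the δ-lactone.

Step 8
Reactants: 13; 14 trimethylsilyl trifluoromethanesulfonate
Product: 15 (6R)-6-[(2S)-1-[(tert-butyldiphenylsilyl)oxy]-4-(trimethylsilyl)-2-[(trimethylsilyl)oxy]but-3-yn-2-yl]-3-methylideneoxan-2-one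
Conditions: TMSOTf, 2,6-lutidine, CH2Cl2, −78 °C
Reagents that add atoms: trimethylsilyl trifluoromethanesulfonate, C[Si](C)(C)OS(=O)(=O)C(F)(F)F
Why: Silylation of the tertiary alcohol, so that it cannot trap the oxocarbenium ion of step 9 as a bicyclic ketal.

Step 9
Reactants: 15; 16 acetylene
Product: 19 (2S)-1-[(tert-butyldiphenylsilyl)oxy]-2-[(2R,6S)-6-ethynyl-5-methylideneoxan-2-yl]-4-(trimethylsilyl)but-3-yn-2-ol, via lactol 17 (not isolated), via silyl ether 18 (not isolated)
Conditions: HC≡CH, n-BuLi, THF, −78 °C, then 15, −78 °C, AcOH quench; Et3SiH, BF3·OEt2, CH2Cl2/MeCN, −78 to −40 °C; then 1 M HCl, THF, 0 °C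
Reagents that add atoms: acetylene, C#C
Why: 1,2-Addition of lithium acetylide to the lactone gives the alkynyl lactol, and Kishi-type ionic reduction (oxocarbenium ion, axial hydride from Et3SiH at the carbon next to oxygen) should give the 2,6-cis oxane and so set C5; the dilute acid work-up removes only the tertiary O-silyl group.

Step 10
Reactants: 19; 20 methyl 2-bromoprop-2-enoate
Product: 21 methyl 2-{(E)-[(1R,2S,5S)-2-{[(tert-butyldiphenylsilyl)oxy]methyl}-6-methylidene-2-[(trimethylsilyl)ethynyl]-3,9-dioxabicyclo[3.3.1]nonan-4-ylidene]methyl}prop-2-enoate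
Conditions: LiHMDS (1.0 equiv), THF, −78 to 0 °C; then 20, Pd(PPh3)4 (5 mol%), THF, 45 °C
Reagents that add atoms: methyl 2-bromoprop-2-enoate, COC(=O)C(Br)=C
Why: Palladium-catalysed cyclisation–coupling of an alkynol with a vinyl halide (anti-oxypalladation of the alkyne bound to the vinylpalladium(II) species, 6-exo-dig attack of the tertiary alkoxide, reductive elimination) should close the 1,4-dioxane and place C11 trans to the ring oxygen (E enol ether).

Step 11
Reactants: 21
Product: 22 methyl 2-{(E)-[(1R,2S,5S)-2-{[(tert-butyldiphenylsilyl)oxy]methyl}-2-ethynyl-6-methylidene-3,9-dioxabicyclo[3.3.1]nonan-4-ylidene]methyl}prop-2-enoate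
Conditions: K2CO3 (0.2 equiv), MeOH, 0 °C
Reagents that add atoms: none
Why: Base-catalysed protiodesilylation of the C-trimethylsilyl alkyne, to which the silyl ether and the enol ether are stable.

Step 12
Reactants: 22; 23 2-methylprop-2-enoic acid
Product: 24 methyl 2-{(E)-[(1R,2S,5S)-2-{[(tert-butyldiphenylsilyl)oxy]methyl}-6-methylidene-2-{(Z)-2-[(2-methylprop-2-enoyl)oxy]ethenyl}-3,9-dioxabicyclo[3.3.1]nonan-4-ylidene]methyl}prop-2-enoate
Conditions: 23 (1.3 equiv), [(p-cymene)RuCl2]2 (1 mol%), P(4-ClC6H4)3 (3 mol%), DMAP (4 mol%), BHT, toluene, 60 °C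
Reagents that add atoms: 2-methylprop-2-enoic acid, CC(=C)C(=O)O
Why: Ruthenium-vinylidene-mediated anti-Markovnikov addition of a carboxylic acid to a terminal alkyne should give the Z enol ester, installing the C8 oxygen and the methacrylate at once, while the DMAP-buffered medium spares the enol ether.

Step 13
Reactants: 24
Product: 25 methyl (1R,5S,7R,8R,9Z)-14-[(tert-butyldiphenylsilyl)oxy]-8-[(2-methylprop-2-enoyl)oxy]-6-oxo-1,5-epoxygermacra-4(15),9,11(13)-trien-12-oate
Conditions: toluene (0.01 M), BHT, silylated sealed tube, 130 °C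
Reagents that add atoms: none
Why: Thermal Claisen rearrangement ([3,3]-sigmatropic shift of the allyl vinyl ether C7=C6–O–C10–C9=C8): the C7–C8 bond forms as the O–C10 bond breaks, so the six-membered 1,4-dioxane grows by two atoms into the eight-membered oxocene and the ten-membered carbocycle closes in the same event. The closest known reaction type is the Claisen ring expansion of 2-alkylidene vinyl cyclic ethers to medium-ring ketones, including 2-methylene-6-vinyl-1,4-dioxanes to oxocenones. Both rings are closed by one concerted, suprafacial C–C bond formation through a chair six-membered transition state fused to the dioxane like a chair–chair bicyclo[3.3.1]nonane; the boat is excluded because the three-atom tether C5–O–C1 cannot then span C6 and C10. C7 is set by the E geometry of the C6=C7 enol ether (C11 equatorial) and C8 by the Z geometry of the enol ester (acyloxy axial); the face is fixed by the C10 stereocentre, whose vinyl group is axial on the dioxane and anti to the C2–C4 bridge, and C10 itself becomes sp2 with C9=C10 cis in the ring. The step needs chair-only transfer of both alkene geometries without E/Z leakage or enol ether hydrolysis, which the rigid bicycle, acid-free glassware and the radical inhibitor should secure; the axial acyloxy group facing the ring oxygen should raise the temperature needed but not change the outcome.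

Step 14
Reactants: 25
Product: 27 (1R,5S,6S,7R,8R,9Z)-14-[(tert-butyldiphenylsilyl)oxy]-1,5-epoxygermacra-4(15),9,11(13)-trien-12,6-olid-8-yl 2-methylprop-2-enoate, via hydroxy ester 26 (not isolated)
Conditions: crude 25, NaBH4, CeCl3·7H2O, MeOH, −78 °C; then CSA (cat.), CH2Cl2, rt
Reagents that add atoms: none
Why: Luche 1,2-reduction of the C6 ketone, with hydride expected anti to the C5–O bond (polar Felkin–Anh) to give the 6S alcohol, which should close the trans-fused γ-lactone by acid-catalysed transesterification onto the C12 methyl ester; using 25 crude and cold limits β-elimination and C7 epimerisation.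

Step 15
Reactants: 27
Product: 28 (1R,5S,6S,7R,8R,9Z)-1,5-epoxy-14-hydroxygermacra-4(15),9,11(13)-trien-12,6-olid-8-yl 2-methylprop-2-enoate
Conditions: HF·pyridine, pyridine, THF, 0 °C to rt
Reagents that add atoms: none
Why: Fluoride-mediated cleavage of the silyl ether under buffered conditions that the esters, the lactone and the alkenes should tolerate.

Step 16
Reactants: 28
Product: 29 (1R,5S,6S,7R,8R,9E)-1,5-epoxy-14-oxogermacra-4(15),9,11(13)-trien-12,6-olid-8-yl 2-methylprop-2-enoate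
Conditions: activated MnO2, CH2Cl2, rt
Reagents that add atoms: none
Why: MnO2 oxidation of the primary allylic alcohol to the enal, which also deactivates the C9=C10 bond for step 17.

Step 17
Reactants: 29; 30 3-chloroperoxybenzoic acid
Product: 31 (1R,4R,5R,6S,7R,8R,9E)-1,5:4,15-diepoxy-14-oxogermacra-9,11(13)-dien-12,6-olid-8-yl 2-methylprop-2-enoate (CNP0257628.1)
Conditions: mCPBA, NaHCO3, CH2Cl2, 0 °C
Reagents that add atoms: 3-chloroperoxybenzoic acid, OOC(=O)c1cccc(Cl)c1
Why: Prilezhaev epoxidation of the only alkene not conjugated to a carbonyl (C4=C15); the peracid should approach from the face opposite the C6–C10 bridge (axial attack on the oxane, anti to the C5–C6 bond), which places the oxirane oxygen as in the target and sets C4.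

**Compound list**

1 | D-erythrulose, (3R)-1,3,4-trihydroxybutan-2-one | O=C(CO)[C@H](O)CO | starting material
2 | 2,2-dimethoxypropane | COC(C)(C)OC | starting material
3 | 1-[(4R)-2,2-dimethyl-1,3-dioxolan-4-yl]-2-hydroxyethan-1-one | O=C(CO)[C@H]1COC(C)(C)O1 | intermediate
4 | tert-butyl(chloro)diphenylsilane | CC(C)(C)[Si](Cl)(c1ccccc1)c1ccccc1 | starting material
5 | 2-[(tert-butyldiphenylsilyl)oxy]-1-[(4R)-2,2-dimethyl-1,3-dioxolan-4-yl]ethan-1-one | O=C(CO[Si](c1ccccc1)(c1ccccc1)C(C)(C)C)[C@H]1COC(C)(C)O1 | intermediate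
6 | ethynyl(trimethyl)silane | C[Si](C)(C)C#C | starting material
7 | (2S)-1-[(tert-butyldiphenylsilyl)oxy]-2-[(4R)-2,2-dimethyl-1,3-dioxolan-4-yl]-4-(trimethylsilyl)but-3-yn-2-ol | C[Si](C)(C)C#C[C@](O)(CO[Si](c1ccccc1)(c1ccccc1)C(C)(C)C)[C@H]1COC(C)(C)O1 | intermediate
8 | (2R,3S)-3-{[(tert-butyldiphenylsilyl)oxy]methyl}-5-(trimethylsilyl)pent-4-yne-1,2,3-triol | C[Si](C)(C)C#C[C@](O)(CO[Si](c1ccccc1)(c1ccccc1)C(C)(C)C)[C@H](O)CO | intermediate
9 | (2R,3S)-3-{[(tert-butyldiphenylsilyl)oxy]methyl}-2,3-dihydroxy-5-(trimethylsilyl)pent-4-yn-1-yl 4-methylbenzenesulfonate | C[Si](C)(C)C#C[C@](O)(CO[Si](c1ccccc1)(c1ccccc1)C(C)(C)C)[C@H](O)COS(=O)(=O)c1ccc(C)cc1 | intermediate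
10 | (2S)-1-[(tert-butyldiphenylsilyl)oxy]-2-[(2R)-oxiran-2-yl]-4-(trimethylsilyl)but-3-yn-2-ol | C[Si](C)(C)C#C[C@](O)(CO[Si](c1ccccc1)(c1ccccc1)C(C)(C)C)[C@H]1CO1 | intermediate
11 | 2-methylprop-2-en-1-ol | C=C(C)CO | starting material
12 | (3S,4R)-3-{[(tert-butyldiphenylsilyl)oxy]methyl}-7-methylidene-1-(trimethylsilyl)oct-1-yne-3,4,8-triol | C[Si](C)(C)C#C[C@](O)(CO[Si](c1ccccc1)(c1ccccc1)C(C)(C)C)[C@H](O)CCC(=C)CO | intermediate
13 | (6R)-6-[(2S)-1-[(tert-butyldiphenylsilyl)oxy]-2-hydroxy-4-(trimethylsilyl)but-3-yn-2-yl]-3-methylideneoxan-2-one | C[Si](C)(C)C#C[C@](O)(CO[Si](c1ccccc1)(c1ccccc1)C(C)(C)C)[C@H]1CCC(=C)C(=O)O1 | intermediate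
14 | trimethylsilyl trifluoromethanesulfonate | C[Si](C)(C)OS(=O)(=O)C(F)(F)F | starting material
15 | (6R)-6-[(2S)-1-[(tert-butyldiphenylsilyl)oxy]-4-(trimethylsilyl)-2-[(trimethylsilyl)oxy]but-3-yn-2-yl]-3-methylideneoxan-2-one | C[Si](C)(C)C#C[C@](O[Si](C)(C)C)(CO[Si](c1ccccc1)(c1ccccc1)C(C)(C)C)[C@H]1CCC(=C)C(=O)O1 | intermediate
16 | acetylene | C#C | starting material
17 | (6R)-6-[(2S)-1-[(tert-butyldiphenylsilyl)oxy]-4-(trimethylsilyl)-2-[(trimethylsilyl)oxy]but-3-yn-2-yl]-2-ethynyl-3-methylideneoxan-2-ol (both configurations at the hemiketal carbon) | C[Si](C)(C)C#C[C@](O[Si](C)(C)C)(CO[Si](c1ccccc1)(c1ccccc1)C(C)(C)C)[C@H]1CCC(=C)C(O)(C#C)O1 | intermediate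
18 | trimethylsilyl ether of 19 at the tertiary hydroxyl, oxane carbons (2R,6S), carbinol carbon (2S) | C[Si](C)(C)C#C[C@](O[Si](C)(C)C)(CO[Si](c1ccccc1)(c1ccccc1)C(C)(C)C)[C@H]1CCC(=C)[C@@H](C#C)O1 | intermediate
19 | (2S)-1-[(tert-butyldiphenylsilyl)oxy]-2-[(2R,6S)-6-ethynyl-5-methylideneoxan-2-yl]-4-(trimethylsilyl)but-3-yn-2-ol | C[Si](C)(C)C#C[C@](O)(CO[Si](c1ccccc1)(c1ccccc1)C(C)(C)C)[C@H]1CCC(=C)[C@@H](C#C)O1 | intermediate
20 | methyl 2-bromoprop-2-enoate | COC(=O)C(Br)=C | starting material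
21 | methyl 2-{(E)-[(1R,2S,5S)-2-{[(tert-butyldiphenylsilyl)oxy]methyl}-6-methylidene-2-[(trimethylsilyl)ethynyl]-3,9-dioxabicyclo[3.3.1]nonan-4-ylidene]methyl}prop-2-enoate | COC(=O)C(=C)/C=C1/O[C@](CO[Si](c2ccccc2)(c2ccccc2)C(C)(C)C)(C#C[Si](C)(C)C)[C@H]2CCC(=C)[C@@H]1O2 | intermediate
22 | methyl 2-{(E)-[(1R,2S,5S)-2-{[(tert-butyldiphenylsilyl)oxy]methyl}-2-ethynyl-6-methylidene-3,9-dioxabicyclo[3.3.1]nonan-4-ylidene]methyl}prop-2-enoate | COC(=O)C(=C)/C=C1/O[C@](CO[Si](c2ccccc2)(c2ccccc2)C(C)(C)C)(C#C)[C@H]2CCC(=C)[C@@H]1O2 | intermediate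
23 | 2-methylprop-2-enoic acid | CC(=C)C(=O)O | starting material
24 | methyl 2-{(E)-[(1R,2S,5S)-2-{[(tert-butyldiphenylsilyl)oxy]methyl}-6-methylidene-2-{(Z)-2-[(2-methylprop-2-enoyl)oxy]ethenyl}-3,9-dioxabicyclo[3.3.1]nonan-4-ylidene]methyl}prop-2-enoate | COC(=O)C(=C)/C=C1/O[C@](CO[Si](c2ccccc2)(c2ccccc2)C(C)(C)C)(/C=C\OC(=O)C(C)=C)[C@H]2CCC(=C)[C@@H]1O2 | intermediate
25 | methyl (1R,5S,7R,8R,9Z)-14-[(tert-butyldiphenylsilyl)oxy]-8-[(2-methylprop-2-enoyl)oxy]-6-oxo-1,5-epoxygermacra-4(15),9,11(13)-trien-12-oate | C=C(C)C(=O)O[C@@H]1/C=C(/CO[Si](c2ccccc2)(c2ccccc2)C(C)(C)C)[C@H]2CCC(=C)[C@H](O2)C(=O)[C@@H]1C(=C)C(=O)OC | intermediate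
26 | methyl (1R,5S,6S,7S,8R,9Z)-14-[(tert-butyldiphenylsilyl)oxy]-6-hydroxy-8-[(2-methylprop-2-enoyl)oxy]-1,5-epoxygermacra-4(15),9,11(13)-trien-12-oate | C=C(C)C(=O)O[C@@H]1/C=C(/CO[Si](c2ccccc2)(c2ccccc2)C(C)(C)C)[C@H]2CCC(=C)[C@H](O2)[C@@H](O)[C@@H]1C(=C)C(=O)OC | intermediate
27 | (1R,5S,6S,7R,8R,9Z)-14-[(tert-butyldiphenylsilyl)oxy]-1,5-epoxygermacra-4(15),9,11(13)-trien-12,6-olid-8-yl 2-methylprop-2-enoate | C=C(C)C(=O)O[C@@H]1/C=C(/CO[Si](c2ccccc2)(c2ccccc2)C(C)(C)C)[C@H]2CCC(=C)[C@H](O2)[C@H]2OC(=O)C(=C)[C@@H]21 | intermediate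
28 | (1R,5S,6S,7R,8R,9Z)-1,5-epoxy-14-hydroxygermacra-4(15),9,11(13)-trien-12,6-olid-8-yl 2-methylprop-2-enoate | C=C(C)C(=O)O[C@@H]1/C=C(/CO)[C@H]2CCC(=C)[C@H](O2)[C@H]2OC(=O)C(=C)[C@@H]21 | intermediate
29 | (1R,5S,6S,7R,8R,9E)-1,5-epoxy-14-oxogermacra-4(15),9,11(13)-trien-12,6-olid-8-yl 2-methylprop-2-enoate | C=C(C)C(=O)O[C@@H]1/C=C(/C=O)[C@H]2CCC(=C)[C@H](O2)[C@H]2OC(=O)C(=C)[C@@H]21 | intermediate
30 | 3-chloroperoxybenzoic acid | OOC(=O)c1cccc(Cl)c1 | starting material
31 | (1R,4R,5R,6S,7R,8R,9E)-1,5:4,15-diepoxy-14-oxogermacra-9,11(13)-dien-12,6-olid-8-yl 2-methylprop-2-enoate (CNP0257628.1) | C=C(C)C(=O)O[C@@H]1/C=C(/C=O)[C@H]2CC[C@@]3(CO3)[C@H](O2)[C@H]2OC(=O)C(=C)[C@@H]21 | target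

**Step count and risks**

Total step count: 17. Longest linear sequence: 17 steps (from D-erythrulose; all other inputs are purchased reagents).

Steps most likely to fail:

Step 13 (ring expansion). The axial acyloxy group of the Z enol ester points at the ring oxygen in the only possible chair transition state, so the rearrangement may be slow and thermal decomposition, E/Z leakage of the enol ether or loss of methacrylic acid from the β-acyloxy ketone may compete. Fallback, from 22: zirconocene-catalysed hydroboration of the terminal alkyne with pinacolborane should give the (E)-alkenylboronate F1. Copper(II)-mediated coupling with chloroacetic acid (Chan–Lam type, retention) should give the (E)-enol chloroacetate F2. Its Claisen ring expansion has the acyloxy group equatorial and should run at lower temperature to the 8-epi ketone F3. Reduction and lactonisation as in step 14 should give the 8-epi lactone chloroacetate F4, and thiourea should remove the chloroacetate to the 8-epi alcohol F5. Mitsunobu esterification with methacrylic acid (PPh3, DIAD) should invert C8 and return to 27.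

Step 10 (cyclisation–coupling). The vinylpalladium species may alkynylate the terminal C–H instead of activating the alkyne for alkoxide attack, or the alkoxide may add to the bromoacrylate. Fallback, from 19: gold(I)-catalysed alkoxycyclisation in the presence of N-iodosuccinimide (anti-oxyauration, iododeauration with retention) should give the (E)-iodomethylidene dioxane F6; Stille coupling with methyl 2-(tributylstannyl)prop-2-enoate (Pd2(dba)3, AsPh3, CuI) returns to 21.

Step 14 (ketone reduction). Facial selectivity in the flexible medium ring may be poor or reversed, and acyl migration from O8 to O6 may compete. Fallback, from 25: the reduction is stopped cold without acid treatment at the 6-epi hydroxy ester F7; the methyl ester is cleaved with Me3SnOH to the 6-epi hydroxy acid F8; Mitsunobu lactonisation (PPh3, DIAD) should close the γ-lactone with inversion at C6 and return to 27.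

**Further compounds**

F1 | step 13 | methyl 2-{(E)-[(1R,2S,5S)-2-{[(tert-butyldiphenylsilyl)oxy]methyl}-6-methylidene-2-[(E)-2-(4,4,5,5-tetramethyl-1,3,2-dioxaborolan-2-yl)ethenyl]-3,9-dioxabicyclo[3.3.1]nonan-4-ylidene]methyl}prop-2-enoate | COC(=O)C(=C)/C=C1/O[C@](CO[Si](c2ccccc2)(c2ccccc2)C(C)(C)C)(/C=C/B2OC(C)(C)C(C)(C)O2)[C@H]2CCC(=C)[C@@H]1O2
F2 | step 13 | methyl 2-{(E)-[(1R,2S,5S)-2-{[(tert-butyldiphenylsilyl)oxy]methyl}-2-{(E)-2-[(chloroacetyl)oxy]ethenyl}-6-methylidene-3,9-dioxabicyclo[3.3.1]nonan-4-ylidene]methyl}prop-2-enoate | COC(=O)C(=C)/C=C1/O[C@](CO[Si](c2ccccc2)(c2ccccc2)C(C)(C)C)(/C=C/OC(=O)CCl)[C@H]2CCC(=C)[C@@H]1O2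
F3 | step 13 | methyl (1R,5S,7R,8S,9Z)-14-[(tert-butyldiphenylsilyl)oxy]-8-[(chloroacetyl)oxy]-6-oxo-1,5-epoxygermacra-4(15),9,11(13)-trien-12-oate | ClCC(=O)O[C@H]1/C=C(/CO[Si](c2ccccc2)(c2ccccc2)C(C)(C)C)[C@H]2CCC(=C)[C@H](O2)C(=O)[C@@H]1C(=C)C(=O)OC
F4 | step 13 | (1R,5S,6S,7R,8S,9Z)-14-[(tert-butyldiphenylsilyl)oxy]-1,5-epoxygermacra-4(15),9,11(13)-trien-12,6-olid-8-yl chloroacetate | ClCC(=O)O[C@H]1/C=C(/CO[Si](c2ccccc2)(c2ccccc2)C(C)(C)C)[C@H]2CCC(=C)[C@H](O2)[C@H]2OC(=O)C(=C)[C@@H]21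
F5 | step 13 | (1R,5S,6S,7R,8S,9Z)-14-[(tert-butyldiphenylsilyl)oxy]-1,5-epoxy-8-hydroxygermacra-4(15),9,11(13)-trien-12,6-olide | O[C@H]1/C=C(/CO[Si](c2ccccc2)(c2ccccc2)C(C)(C)C)[C@H]2CCC(=C)[C@H](O2)[C@H]2OC(=O)C(=C)[C@@H]21
F6 | step 10 | (1R,2S,4E,5S)-2-{[(tert-butyldiphenylsilyl)oxy]methyl}-4-(iodomethylidene)-6-methylidene-2-[(trimethylsilyl)ethynyl]-3,9-dioxabicyclo[3.3.1]nonane | I/C=C1/O[C@](CO[Si](c2ccccc2)(c2ccccc2)C(C)(C)C)(C#C[Si](C)(C)C)[C@H]2CCC(=C)[C@@H]1O2
F7 | step 14 | methyl (1R,5S,6R,7S,8R,9Z)-14-[(tert-butyldiphenylsilyl)oxy]-6-hydroxy-8-[(2-methylprop-2-enoyl)oxy]-1,5-epoxygermacra-4(15),9,11(13)-trien-12-oate | C=C(C)C(=O)O[C@@H]1/C=C(/CO[Si](c2ccccc2)(c2ccccc2)C(C)(C)C)[C@H]2CCC(=C)[C@H](O2)[C@H](O)[C@@H]1C(=C)C(=O)OC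
F8 | step 14 | (1R,5S,6R,7S,8R,9Z)-14-[(tert-butyldiphenylsilyl)oxy]-6-hydroxy-8-[(2-methylprop-2-enoyl)oxy]-1,5-epoxygermacra-4(15),9,11(13)-trien-12-oic acid | C=C(C)C(=O)O[C@@H]1/C=C(/CO[Si](c2ccccc2)(c2ccccc2)C(C)(C)C)[C@H]2CCC(=C)[C@H](O2)[C@H](O)[C@@H]1C(=C)C(=O)O
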